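**Retrosynthetic overview** (germacrane numbering: ring C1–C10, lactone carbons C11–C13, methyls C14/C15; C5 carbinol, C6 lactone carbinol, C8 ester carbon)
1. Last bond C4–C5: intramolecular Nozaki–Hiyama–Kishi addition of a (Z)-β-iodoenone to a C5 aldehyde closes the ten-membered ring and sets C5.
2. The cis butyrolactone is not made directly: a six-membered α-methylene lactone (acyl on O5) with a free O6 is translactonised to the five-membered O6 lactone, which releases C5 as CH2OH.
3. Bond C7–C8: Barbier allylation of a (Z,Z)-iododienone aldehyde (fragment B) with a chiral 3-(bromomethyl)-5-silyloxy-5,6-dihydropyran-2-one (fragment A) sets C7 and C8 from C6; the tiglate is then put on O8.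
4. Fragment A comes from (R)-but-3-ene-1,2-diol and 2-(bromomethyl)acrylic acid by ring-closing metathesis; fragment B from 4-methyl-5,6-dihydro-2H-pyran-2-one by acetylide opening, hydroiodination and oxidation.
5. Ring order: six-membered lactone (metathesis), five-membered lactone (translactonisation), ten-membered carbocycle (chromium-mediated closure).

Assumption: the five compounds marked starting material in the compound list are bought as such, the diol as its (R)-enantiomer.

Step 1
Reactants: 1 (2R)-but-3-ene-1,2-diol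
Product: 2 (3R)-3,4-bis(tert-butyldimethylsilyloxy)but-1-ene
Conditions: TBSCl (2.3 equiv), imidazole, DMF, rt
Reagents that add atoms: tert-butyldimethylsilyl chloride, CC(C)(C)[Si](C)(C)Cl
Why: Double silyl ether formation (silylation) protects both hydroxyls and does not touch the stereocenter that becomes C6 of the target.

Step 2
Reactants: 2 (3R)-3,4-bis(tert-butyldimethylsilyloxy)but-1-ene
Product: 3 (2R)-2-(tert-butyldimethylsilyloxy)but-3-en-1-ol
Conditions: HF·pyridine, pyridine, THF, 0 °C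
Reagents that add atoms: none
Why: Selective desilylation, because buffered HF·pyridine cleaves the unhindered primary silyl ether far faster than the secondary allylic one, so only the CH2OH that becomes C5 is freed.

Step 3
Reactants: 3 (2R)-2-(tert-butyldimethylsilyloxy)but-3-en-1-ol; 4 2-(bromomethyl)prop-2-enoic acid
Product: 6 (2R)-2-(tert-butyldimethylsilyloxy)but-3-en-1-yl 2-(bromomethyl)prop-2-enoate, via 2-(bromomethyl)prop-2-enoyl chloride 5 (not isolated)
Conditions: 4, (COCl)2, DMF (cat.), CH2Cl2, 0 °C to rt; then 3, 2,6-lutidine, CH2Cl2, −20 to 0 °C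
Reagents that add atoms: none
Why: Esterification through the acid chloride made in the flask, with the hindered base 2,6-lutidine chosen so that the allylic bromide is not quaternised; no stereocenter is involved.

Step 4
Reactants: 6 (2R)-2-(tert-butyldimethylsilyloxy)but-3-en-1-yl 2-(bromomethyl)prop-2-enoate
Product: 7 (5R)-3-(bromomethyl)-5-(tert-butyldimethylsilyloxy)-5,6-dihydro-2H-pyran-2-one
Conditions: second-generation Grubbs catalyst (10 mol %), toluene (5 mM), 80 °C
Reagents that add atoms: none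
Why: Ring-closing metathesis of the vinyl group onto the 1,1-disubstituted acrylate expels ethylene and gives the six-membered unsaturated lactone whose endocyclic double bond carries the CH2Br on the carbonyl side, as needed for an allyl donor.

Step 5
Reactants: 8 4-methyl-5,6-dihydro-2H-pyran-2-one; 9 1-propynyllithium
Product: 11 (5Z)-8-hydroxy-6-methyloct-5-en-2-yn-4-one, via lithium hemiketal alkoxide 10 (not isolated)
Conditions: 9 (1.05 equiv), THF, −78 °C; then H2O, −78 °C to rt
Reagents that add atoms: none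
Why: Nucleophilic acyl substitution (acetylide 1,2-addition to a lactone), where the tetrahedral lithium alkoxide survives at −78 °C and opens only on quench, so over-addition is avoided and the Z alkene geometry is inherited from the ring.

Step 6
Reactants: 11 (5Z)-8-hydroxy-6-methyloct-5-en-2-yn-4-one
Product: 12 (2Z,5Z)-8-hydroxy-2-iodo-6-methylocta-2,5-dien-4-one
Conditions: NaI (1.5 equiv), AcOH, rt, dark
Reagents that add atoms: sodium iodide, [Na+].[I-]
Why: Conjugate hydroiodination of the ynone, a kinetic anti addition of HI that places iodine cis to the carbonyl and so fixes the Z geometry of the future C3=C4 bond.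

Step 7
Reactants: 12 (2Z,5Z)-8-hydroxy-2-iodo-6-methylocta-2,5-dien-4-one
Product: 13 (3Z,6Z)-7-iodo-3-methyl-5-oxoocta-3,6-dienal
Conditions: Dess–Martin periodinane, NaHCO3, CH2Cl2, 0 °C; used at once without chromatography
Reagents that add atoms: none
Why: Dess–Martin oxidation of the primary alcohol under buffered conditions gives the β,γ-unsaturated aldehyde without moving the Z double bond into conjugation.

Step 8
Reactants: 7 (5R)-3-(bromomethyl)-5-(tert-butyldimethylsilyloxy)-5,6-dihydro-2H-pyran-2-one; 13 (3Z,6Z)-7-iodo-3-methyl-5-oxoocta-3,6-dienal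
Product: 15 (4R,5R)-5-(tert-butyldimethylsilyloxy)-4-[(1S,3Z,6Z)-1-hydroxy-7-iodo-3-methyl-5-oxoocta-3,6-dien-1-yl]-3-methylideneoxan-2-one, via allylzinc bromide 14 (not isolated)
Conditions: Zn dust (activated), THF/sat. aq. NH4Cl (2:1), 0 °C, short reaction time
Reagents that add atoms: none
Why: Barbier allylation through a Zimmerman–Traxler chair in which the ring carbon C6 and the aldehyde chain are both equatorial (anti C7/C8 relationship) and the aldehyde approaches C7 on the face opposite the neighbouring non-coordinating OTBS group, so that C7 (R) and C8 (S) are both set from C6.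

Step 9
Reactants: 15 (4R,5R)-5-(tert-butyldimethylsilyloxy)-4-[(1S,3Z,6Z)-1-hydroxy-7-iodo-3-methyl-5-oxoocta-3,6-dien-1-yl]-3-methylideneoxan-2-one; 16 (2E)-2-methylbut-2-enoyl chloride (tigloyl chloride)
Product: 17 (1S,3Z,6Z)-1-[(4R,5R)-5-(tert-butyldimethylsilyloxy)-3-methylidene-2-oxooxan-4-yl]-7-iodo-3-methyl-5-oxoocta-3,6-dien-1-yl (2E)-2-methylbut-2-enoate
Conditions: 16 (1.5 equiv), pyridine, CH2Cl2, 0 °C to rt
Reagents that add atoms: none
Why: Esterification (O-acylation with an acid chloride) proceeds with retention at C8 and caps O8 before it can attack the lactone carbonyl.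

Step 10
Reactants: 17 (1S,3Z,6Z)-1-[(4R,5R)-5-(tert-butyldimethylsilyloxy)-3-methylidene-2-oxooxan-4-yl]-7-iodo-3-methyl-5-oxoocta-3,6-dien-1-yl (2E)-2-methylbut-2-enoate
Product: 19 (1S,3Z,6Z)-1-[(2R,3R)-2-(hydroxymethyl)-4-methylidene-5-oxooxolan-3-yl]-7-iodo-3-methyl-5-oxoocta-3,6-dien-1-yl (2E)-2-methylbut-2-enoate, via desilylated six-membered hydroxy lactone 18 (not isolated)
Conditions: HF·pyridine, pyridine, THF, 0 °C to rt; then CSA (10 mol %), CH2Cl2, rt
Reagents that add atoms: none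
Why: Desilylation followed by acid-catalysed translactonisation, driven by the greater stability of the five-membered α-methylene lactone, moves the acyl group from O5 to O6 without breaking any bond to C6 or C7, so the trans OH/side-chain relationship of the six-membered ring becomes the cis-disposed C5/C8 substituents of the butyrolactone.

Step 11
Reactants: 19 (1S,3Z,6Z)-1-[(2R,3R)-2-(hydroxymethyl)-4-methylidene-5-oxooxolan-3-yl]-7-iodo-3-methyl-5-oxoocta-3,6-dien-1-yl (2E)-2-methylbut-2-enoate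
Product: 20 (1S,3Z,6Z)-1-[(2R,3R)-2-formyl-4-methylidene-5-oxooxolan-3-yl]-7-iodo-3-methyl-5-oxoocta-3,6-dien-1-yl (2E)-2-methylbut-2-enoate
Conditions: Dess–Martin periodinane, NaHCO3, CH2Cl2, 0 °C
Reagents that add atoms: none
Why: Dess–Martin oxidation gives the α-acyloxy aldehyde under buffered non-basic conditions that do not epimerise C6.

Step 12
Reactants: 20 (1S,3Z,6Z)-1-[(2R,3R)-2-formyl-4-methylidene-5-oxooxolan-3-yl]-7-iodo-3-methyl-5-oxoocta-3,6-dien-1-yl (2E)-2-methylbut-2-enoate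
Product: 22 (3aR,4S,6Z,9Z,11S,11aR)-11-hydroxy-6,10-dimethyl-3-methylidene-2,8-dioxo-2,3,3a,4,5,8,11,11a-octahydrocyclodeca[b]furan-4-yl (2E)-2-methylbut-2-enoate, via alkenylchromium dichloride 21 (not isolated)
Conditions: CrCl2 (8 equiv), NiCl2 (2 mol %), degassed DMSO/THF (3:1), 2 mM, slow addition, rt
Reagents that add atoms: none
Why: Intramolecular Nozaki–Hiyama–Kishi reaction, in which the alkenylchromium formed with retention of the Z geometry adds to the aldehyde anti to the C6–O bond (Felkin–Anh sense) to close the ten-membered ring and set C5 (S).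

**Compound list**
1 | (2R)-but-3-ene-1,2-diol | C=C[C@@H](O)CO | starting material
2 | (3R)-3,4-bis(tert-butyldimethylsilyloxy)but-1-ene | C=C[C@@H](O[Si](C)(C)C(C)(C)C)CO[Si](C)(C)C(C)(C)C | intermediate
3 | (2R)-2-(tert-butyldimethylsilyloxy)but-3-en-1-ol | C=C[C@@H](O[Si](C)(C)C(C)(C)C)CO | intermediate
4 | 2-(bromomethyl)prop-2-enoic acid | C=C(CBr)C(=O)O | starting material
5 | 2-(bromomethyl)prop-2-enoyl chloride (made in the flask) | C=C(CBr)C(=O)Cl | intermediate
6 | (2R)-2-(tert-butyldimethylsilyloxy)but-3-en-1-yl 2-(bromomethyl)prop-2-enoate | C=C[C@@H](O[Si](C)(C)C(C)(C)C)COC(=O)C(=C)CBr | intermediate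
7 | (5R)-3-(bromomethyl)-5-(tert-butyldimethylsilyloxy)-5,6-dihydro-2H-pyran-2-one (fragment A) | O=C1OC[C@H](O[Si](C)(C)C(C)(C)C)C=C1CBr | intermediate
8 | 4-methyl-5,6-dihydro-2H-pyran-2-one | CC1=CC(=O)OCC1 | starting material
9 | 1-propynyllithium | [Li]C#CC | starting material
10 | lithium 4-methyl-2-(prop-1-yn-1-yl)-5,6-dihydro-2H-pyran-2-olate (lithium hemiketal alkoxide, racemic transient centre, not isolated) | CC#CC1([O-])OCCC(C)=C1.[Li+] | intermediate
11 | (5Z)-8-hydroxy-6-methyloct-5-en-2-yn-4-one | CC#CC(=O)/C=C(/C)CCO | intermediate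
12 | (2Z,5Z)-8-hydroxy-2-iodo-6-methylocta-2,5-dien-4-one | I/C(C)=C\C(=O)/C=C(/C)CCO | intermediate
13 | (3Z,6Z)-7-iodo-3-methyl-5-oxoocta-3,6-dienal (fragment B) | I/C(C)=C\C(=O)/C=C(/C)CC=O | intermediate
14 | [(5R)-5-(tert-butyldimethylsilyloxy)-2-oxo-5,6-dihydro-2H-pyran-3-yl]methylzinc bromide (allylzinc bromide, not isolated) | O=C1OC[C@H](O[Si](C)(C)C(C)(C)C)C=C1C[Zn]Br | intermediate
15 | (4R,5R)-5-(tert-butyldimethylsilyloxy)-4-[(1S,3Z,6Z)-1-hydroxy-7-iodo-3-methyl-5-oxoocta-3,6-dien-1-yl]-3-methylideneoxan-2-one | C=C1C(=O)OC[C@H](O[Si](C)(C)C(C)(C)C)[C@H]1[C@@H](O)C/C(C)=C\C(=O)/C=C(/C)I | intermediate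
16 | (2E)-2-methylbut-2-enoyl chloride (tigloyl chloride) | C/C=C(\C)C(=O)Cl | starting material
17 | (1S,3Z,6Z)-1-[(4R,5R)-5-(tert-butyldimethylsilyloxy)-3-methylidene-2-oxooxan-4-yl]-7-iodo-3-methyl-5-oxoocta-3,6-dien-1-yl (2E)-2-methylbut-2-enoate | C=C1C(=O)OC[C@H](O[Si](C)(C)C(C)(C)C)[C@H]1[C@@H](OC(=O)/C(C)=C/C)C/C(C)=C\C(=O)/C=C(/C)I | intermediate
18 | (1S,3Z,6Z)-1-[(4S,5R)-5-hydroxy-3-methylidene-2-oxooxan-4-yl]-7-iodo-3-methyl-5-oxoocta-3,6-dien-1-yl (2E)-2-methylbut-2-enoate (desilylated six-membered lactone, not isolated) | C=C1C(=O)OC[C@H](O)[C@H]1[C@@H](OC(=O)/C(C)=C/C)C/C(C)=C\C(=O)/C=C(/C)I | intermediate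
19 | (1S,3Z,6Z)-1-[(2R,3R)-2-(hydroxymethyl)-4-methylidene-5-oxooxolan-3-yl]-7-iodo-3-methyl-5-oxoocta-3,6-dien-1-yl (2E)-2-methylbut-2-enoate | C=C1C(=O)O[C@@H](CO)[C@H]1[C@@H](OC(=O)/C(C)=C/C)C/C(C)=C\C(=O)/C=C(/C)I | intermediate
20 | (1S,3Z,6Z)-1-[(2R,3R)-2-formyl-4-methylidene-5-oxooxolan-3-yl]-7-iodo-3-methyl-5-oxoocta-3,6-dien-1-yl (2E)-2-methylbut-2-enoate | C=C1C(=O)O[C@@H](C=O)[C@H]1[C@@H](OC(=O)/C(C)=C/C)C/C(C)=C\C(=O)/C=C(/C)I | intermediate
21 | alkenylchromium dichloride derived from 20 (CrCl2 group in place of iodine, not isolated) | C=C1C(=O)O[C@@H](C=O)[C@H]1[C@@H](OC(=O)/C(C)=C/C)C/C(C)=C\C(=O)/C=C(/C)[Cr](Cl)Cl | intermediate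
22 | (3aR,4S,6Z,9Z,11S,11aR)-11-hydroxy-6,10-dimethyl-3-methylidene-2,8-dioxo-2,3,3a,4,5,8,11,11a-octahydrocyclodeca[b]furan-4-yl (2E)-2-methylbut-2-enoate | C=C1C(=O)O[C@@H]2[C@H]1[C@@H](OC(=O)/C(C)=C/C)C/C(C)=C\C(=O)/C=C(/C)[C@@H]2O | target

**Totals**
Total step count: 12. Longest linear sequence: 9 steps (steps 1–4 and 8–12, from 1); the other branch is 8 steps from 8 (steps 5–7, then 8–12).

**Three steps most likely to fail, with fallbacks**

Step 4 (metathesis). The acrylate partner is 1,1-disubstituted and carries an allylic bromide, so the closure may be slow and the catalyst may die. The fallback sets out from 3 and comes back at 7. Acylate 3 with acryloyl chloride (i-Pr2NEt, CH2Cl2, −78 °C) to give (2R)-2-(tert-butyldimethylsilyloxy)but-3-en-1-yl prop-2-enoate F1. Close this unhindered acrylate with the second-generation Grubbs catalyst (CH2Cl2, 40 °C) to give (5R)-5-(tert-butyldimethylsilyloxy)-5,6-dihydro-2H-pyran-2-one F2. Install the side arm afterwards by Morita–Baylis–Hillman hydroxymethylation (aq. CH2O, imidazole, THF/H2O), which gives (5R)-5-(tert-butyldimethylsilyloxy)-3-(hydroxymethyl)-5,6-dihydro-2H-pyran-2-one F3. Appel bromination (CBr4, PPh3, CH2Cl2, 0 °C) then gives 7.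

Step 8 (Barbier union). Four things can go wrong here: the aldehyde 13 is fragile, the allylzinc can lose silanolate by 1,4-elimination, zinc can attack the iodoenone, and the new O8 alkoxide can capture the lactone carbonyl. The fallback sets out from 7 and comes back at 15. Convert 7 with B2pin2 and Pd2(dba)3 (DMSO, rt) into the isolable allylboronate (5R)-5-(tert-butyldimethylsilyloxy)-3-[(4,4,5,5-tetramethyl-1,3,2-dioxaborolan-2-yl)methyl]-5,6-dihydro-2H-pyran-2-one F4. Add it to 13 under anhydrous, metal-free conditions (toluene, 4 Å sieves, 40 °C, Sc(OTf)3 10 mol % if slow). The closed six-membered allylboration transition state gives the same anti adduct on the face opposite OTBS, and aqueous work-up of the borate gives 15.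

Step 12 (ten-membered ring closure). The planar cross-conjugated Z,Z-dienone makes the seco chain stiff, so oligomers or poor C5 selectivity are possible. The fallback sets out from 19 and comes back at 22. Reduce the dienone carbonyl of 19 (NaBH4, CeCl3·7H2O, MeOH, −78 °C, Luche 1,2-reduction) to the more flexible diol (1S,3Z,6Z)-5-hydroxy-1-[(2R,3R)-2-(hydroxymethyl)-4-methylidene-5-oxooxolan-3-yl]-7-iodo-3-methylocta-3,6-dien-1-yl (2E)-2-methylbut-2-enoate F5, as both epimers at the new carbinol. Oxidise only the primary alcohol (TEMPO cat., PhI(OAc)2, CH2Cl2) to the hydroxy aldehyde (1S,3Z,6Z)-1-[(2R,3R)-2-formyl-4-methylidene-5-oxooxolan-3-yl]-5-hydroxy-7-iodo-3-methylocta-3,6-dien-1-yl (2E)-2-methylbut-2-enoate F6. Close the ring with CrCl2/NiCl2 in DMSO at high dilution to give the macrocyclic diol (3aR,4S,6Z,9Z,11S,11aR)-8,11-dihydroxy-6,10-dimethyl-3-methylidene-2-oxo-2,3,3a,4,5,8,11,11a-octahydrocyclodeca[b]furan-4-yl (2E)-2-methylbut-2-enoate F7. Finally oxidise the doubly allylic C2 alcohol selectively with MnO2 (CH2Cl2, rt) to reach 22.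

Further compounds
F1 | step 4 | (2R)-2-(tert-butyldimethylsilyloxy)but-3-en-1-yl prop-2-enoate | C=C[C@@H](O[Si](C)(C)C(C)(C)C)COC(=O)C=C
F2 | step 4 | (5R)-5-(tert-butyldimethylsilyloxy)-5,6-dihydro-2H-pyran-2-one | O=C1OC[C@H](O[Si](C)(C)C(C)(C)C)C=C1
F3 | step 4 | (5R)-5-(tert-butyldimethylsilyloxy)-3-(hydroxymethyl)-5,6-dihydro-2H-pyran-2-one | O=C1OC[C@H](O[Si](C)(C)C(C)(C)C)C=C1CO
F4 | step 8 | (5R)-5-(tert-butyldimethylsilyloxy)-3-[(4,4,5,5-tetramethyl-1,3,2-dioxaborolan-2-yl)methyl]-5,6-dihydro-2H-pyran-2-one | O=C1OC[C@H](O[Si](C)(C)C(C)(C)C)C=C1CB2OC(C)(C)C(C)(C)O2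
F5 | step 12 | (1S,3Z,6Z)-5-hydroxy-1-[(2R,3R)-2-(hydroxymethyl)-4-methylidene-5-oxooxolan-3-yl]-7-iodo-3-methylocta-3,6-dien-1-yl (2E)-2-methylbut-2-enoate, both epimers at chain C5 | C=C1C(=O)O[C@@H](CO)[C@H]1[C@@H](OC(=O)/C(C)=C/C)C/C(C)=C\C(O)/C=C(/C)I
F6 | step 12 | (1S,3Z,6Z)-1-[(2R,3R)-2-formyl-4-methylidene-5-oxooxolan-3-yl]-5-hydroxy-7-iodo-3-methylocta-3,6-dien-1-yl (2E)-2-methylbut-2-enoate, both epimers at chain C5 | C=C1C(=O)O[C@@H](C=O)[C@H]1[C@@H](OC(=O)/C(C)=C/C)C/C(C)=C\C(O)/C=C(/C)I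
F7 | step 12 | (3aR,4S,6Z,9Z,11S,11aR)-8,11-dihydroxy-6,10-dimethyl-3-methylidene-2-oxo-2,3,3a,4,5,8,11,11a-octahydrocyclodeca[b]furan-4-yl (2E)-2-methylbut-2-enoate, both epimers at ring C8 | C=C1C(=O)O[C@@H]2[C@H]1[C@@H](OC(=O)/C(C)=C/C)C/C(C)=C\C(O)/C=C(/C)[C@@H]2O
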